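**Retrosynthetic overview**

- The benzil C6–C(=O) bond is cut last: a 6-lithio-2H-chromene (from the 6-bromide) is acylated with the dimethyl-ketal Weinreb amide of 4-methoxyphenylglyoxylic acid, and aqueous acid then frees the diketone and the C7 phenol.
- The strategy rests on the only alkene, C3=C4 of the pyran ring, which sits between the quaternary C2 and C4a of ring B (the chromene benzene ring). It is made by ring-closing metathesis of a 2-vinylaryl 1,1-dimethylallyl ether; the pyran is the only ring formed.
- The formyl carbon of 2,4-dihydroxy-6-methoxybenzaldehyde becomes C4. It already lies between the C5 methoxy group and the oxygen that becomes O1, so no aromatic substitution decides where the pyran is fused.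
- The diene comes from that aldehyde: MOM on the para hydroxyl, tertiary propargyl ether on the chelated hydroxyl, semi-hydrogenation, bromination of the future C6, Wittig methylenation.
- The C6 bromine is set before ring closure. On the open-chain ether only the hydrogen between OMe and OMOM has two small coordinating neighbours; after closure the exposed ring oxygen O1 would make C8 a competing lithiation site.

Key step: step 6

Assumption: the 2'-hydroxybenzil is taken in the open diketone form of the SMILES (a cyclic hemiketal tautomer, if present at equilibrium, is the same substance), and 2,4-dihydroxy-6-methoxybenzaldehyde is bought.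

**Route**

Step 1
Reactants: 1 2,4-dihydroxy-6-methoxybenzaldehyde
Product: 2 2-hydroxy-6-methoxy-4-(methoxymethoxy)benzaldehyde
Conditions: MOMCl (1.05 equiv), K2CO3, acetone, 0 °C → rt
Reagents that add atoms: chloromethyl methyl ether, COCCl
Why: Williamson etherification should stop at the free, more acidic 4-hydroxyl because the 2-hydroxyl is held in a hydrogen bond to the formyl group and is much less nucleophilic.

Step 2
Reactants: 2 2-hydroxy-6-methoxy-4-(methoxymethoxy)benzaldehyde; 3 3-chloro-3-methylbut-1-yne
Product: 4 2-methoxy-4-(methoxymethoxy)-6-[(2-methylbut-3-yn-2-yl)oxy]benzaldehyde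
Conditions: DBU, CuCl2·2H2O (cat.), MeCN, 0 °C → rt
Reagents that add atoms: 3-chloro-3-methylbut-1-yne (3), CC(C)(Cl)C#C
Why: Copper-catalysed propargylic etherification of the tertiary chloride is the standard entry to aryl 1,1-dimethylpropargyl ethers and should alkylate even the chelated, electron-poor salicylaldehyde hydroxyl at 0 °C, far below the temperature of the propargyl Claisen rearrangement.

Step 3
Reactants: 4 2-methoxy-4-(methoxymethoxy)-6-[(2-methylbut-3-yn-2-yl)oxy]benzaldehyde
Product: 5 2-methoxy-4-(methoxymethoxy)-6-[(2-methylbut-3-en-2-yl)oxy]benzaldehyde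
Conditions: H2 (1 atm), Pd on CaCO3 poisoned with Pb(OAc)2 (Lindlar catalyst), quinoline, EtOAc, rt
Reagents that add atoms: none
Why: Lindlar semi-hydrogenation should stop at the alkene because the poisoned palladium surface binds the terminal alkyne much more strongly than the product alkene, and it leaves the aldehyde, the MOM ether and the aryl ether untouched.

Step 4
Reactants: 5 2-methoxy-4-(methoxymethoxy)-6-[(2-methylbut-3-en-2-yl)oxy]benzaldehyde
Product: 9 3-bromo-2-methoxy-4-(methoxymethoxy)-6-[(2-methylbut-3-en-2-yl)oxy]benzaldehyde, via lithium amino alkoxide 6 (not isolated), via ring-lithiated amino alkoxide 7 (not isolated), via brominated amino alkoxide 8 (not isolated)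
Conditions: lithium 4-methylpiperazin-1-ide (from 1-methylpiperazine, n-BuLi), THF, −20 °C; s-BuLi, TMEDA, −78 °C; BrCl2C–CCl2Br, −78 → 0 °C; H2O
Reagents that add atoms: 1,2-dibromo-1,1,2,2-tetrachloroethane, ClC(Cl)(Br)C(Cl)(Cl)Br
Why: Directed ortho-metalation on an in situ protected aldehyde: the lithium amide adds to the formyl group to give an α-amino alkoxide that is inert to alkyllithiums, the MOM ether then steers s-BuLi to the one ring hydrogen between two small coordinating groups (OMOM and OMe) and away from the hydrogen beside the bulky, weakly coordinating tertiary aryl ether oxygen, the aryllithium takes bromine from BrCl2C–CCl2Br, and water returns the aldehyde; at −78 °C the allyl ether should survive the base.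

Step 5
Reactants: 9 3-bromo-2-methoxy-4-(methoxymethoxy)-6-[(2-methylbut-3-en-2-yl)oxy]benzaldehyde; 10 methyltriphenylphosphonium bromide
Product: 12 2-bromo-4-ethenyl-3-methoxy-1-(methoxymethoxy)-5-[(2-methylbut-3-en-2-yl)oxy]benzene, via methylidenetriphenylphosphorane 11 (not isolated)
Conditions: KOtBu, THF, 0 °C; then 9, 0 °C → rt
Reagents that add atoms: methyltriphenylphosphonium bromide (10), C[P+](c1ccccc1)(c1ccccc1)c1ccccc1.[Br-]
Why: Wittig methylenation with the non-stabilised ylide is reliable for di-ortho-substituted, electron-rich benzaldehydes and should touch neither the aryl bromide nor the tertiary allyl ether.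

Step 6
Reactants: 12 2-bromo-4-ethenyl-3-methoxy-1-(methoxymethoxy)-5-[(2-methylbut-3-en-2-yl)oxy]benzene
Product: 13 6-bromo-5-methoxy-7-(methoxymethoxy)-2,2-dimethyl-2H-chromene
Conditions: second-generation Grubbs catalyst RuCl2(=CHPh)(H2IMes)(PCy3) (5 mol%), CH2Cl2 (0.01 M), 25–30 °C, argon purge
Reagents that add atoms: none
Why: Ring-closing olefin metathesis: the ruthenium benzylidene exchanges onto one terminal alkene of 12 (most likely the styrene) by [2+2] cycloaddition and cycloreversion, the new alkylidene adds across the second terminal alkene of the same molecule, and cycloreversion of the ruthenacyclobutane releases the C3=C4 bond and a ruthenium methylidene that carries the chain, with loss of ethene. The closest known reaction type is the ring-closing metathesis of 2-vinylaryl allyl ethers to 2H-chromenes. The pyran closes as a six-membered ring in which both alkene carbons become ring atoms (C3 and C4); the ring enforces the cis alkene and no stereocentre is formed. The step needs ring closure to win over intermolecular metathesis and over the thermal [3,3] shift of the aryl 1,1-dimethylallyl ether to the free ortho carbon (the future C8); high dilution, the gem-dimethyl group at C2 that holds the two alkenes close, and a temperature near ambient should secure this. Neither alkene carries an allylic hydrogen, so ruthenium hydride isomerisation cannot divert the diene, and the aryl bromide, MOM ether and methyl ether are spectators.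

Step 7
Reactants: 14 methyl 2-(4-methoxyphenyl)-2-oxoacetate
Product: 15 methyl 2,2-dimethoxy-2-(4-methoxyphenyl)acetate
Conditions: HC(OMe)3, MeOH, H2SO4 (cat.), reflux
Reagents that add atoms: trimethyl orthoformate, COC(OC)OC; methanol, CO
Why: Acid-catalysed ketalisation driven by the orthoformate masks the aryl ketone, the more electrophilic carbonyl of the α-keto ester, as its dimethyl ketal (the 4-methoxyphenyl group stabilises the oxocarbenium intermediate) before organometallic chemistry.

Step 8
Reactants: 15 methyl 2,2-dimethoxy-2-(4-methoxyphenyl)acetate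
Product: 16 N,2,2-trimethoxy-2-(4-methoxyphenyl)-N-methylacetamide
Conditions: MeNH(OMe)·HCl, i-PrMgCl, THF, −20 → 0 °C
Reagents that add atoms: N,O-dimethylhydroxylamine hydrochloride, CNOC.Cl
Why: Weinreb amide formation: the chloromagnesium amide made in situ aminolyses the methyl ester directly, and the two α-oxygen atoms activate the hindered ester towards attack.

Step 9
Reactants: 13 6-bromo-5-methoxy-7-(methoxymethoxy)-2,2-dimethyl-2H-chromene; 16 N,2,2-trimethoxy-2-(4-methoxyphenyl)-N-methylacetamide
Product: 19 1-[5-methoxy-7-(methoxymethoxy)-2,2-dimethyl-2H-chromen-6-yl]-2,2-dimethoxy-2-(4-methoxyphenyl)ethan-1-one, via 6-lithiochromene 17 (not isolated), via lithium hemiaminal adduct 18 (not isolated)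
Conditions: t-BuLi (2 equiv), THF, −78 °C; then 16, −78 °C → rt; H2O
Reagents that add atoms: N,2,2-trimethoxy-2-(4-methoxyphenyl)-N-methylacetamide (16), CON(C)C(=O)C(OC)(OC)c1ccc(OC)cc1
Why: Bromine–lithium exchange is regiospecific, so the aryllithium can only sit at C6, and the Weinreb ketone synthesis gives a chelated tetrahedral adduct that survives until aqueous work-up, which prevents over-addition and keeps the ketal in place.

Step 10
Reactants: 19 1-[5-methoxy-7-(methoxymethoxy)-2,2-dimethyl-2H-chromen-6-yl]-2,2-dimethoxy-2-(4-methoxyphenyl)ethan-1-one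
Product: 20 1-(7-hydroxy-5-methoxy-2,2-dimethyl-2H-chromen-6-yl)-2-(4-methoxyphenyl)ethane-1,2-dione
Conditions: 2 M aq. HCl, THF, 45 °C
Reagents that add atoms: water, O
Why: Acidic acetal hydrolysis should cleave the dimethyl ketal (through the 4-methoxyphenyl-stabilised oxocarbenium ion) and the MOM ether in one operation, and the 2,2-dimethylchromene, deactivated by the C6 acyl group, should tolerate dilute HCl at this temperature.

**Compound list**

1 | 2,4-dihydroxy-6-methoxybenzaldehyde | COc1cc(O)cc(O)c1C=O | starting material
2 | 2-hydroxy-6-methoxy-4-(methoxymethoxy)benzaldehyde | COCOc1cc(O)c(C=O)c(OC)c1 | intermediate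
3 | 3-chloro-3-methylbut-1-yne | CC(C)(Cl)C#C | starting material
4 | 2-methoxy-4-(methoxymethoxy)-6-[(2-methylbut-3-yn-2-yl)oxy]benzaldehyde | COCOc1cc(OC)c(C=O)c(OC(C)(C)C#C)c1 | intermediate
5 | 2-methoxy-4-(methoxymethoxy)-6-[(2-methylbut-3-en-2-yl)oxy]benzaldehyde | COCOc1cc(OC)c(C=O)c(OC(C)(C)C=C)c1 | intermediate
6 | lithium {2-methoxy-4-(methoxymethoxy)-6-[(2-methylbut-3-en-2-yl)oxy]phenyl}(4-methylpiperazin-1-yl)methanolate | [Li+].[O-]C(N1CCN(C)CC1)c1c(OC)cc(OCOC)cc1OC(C)(C)C=C | intermediate (not isolated)
7 | 3-lithio derivative of 6 (lithium on the ring carbon between OMe and OMOM) | [Li+].[O-]C(N1CCN(C)CC1)c1c(OC)c([Li])c(OCOC)cc1OC(C)(C)C=C | intermediate (not isolated)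
8 | 3-bromo derivative of 6 (bromine on the ring carbon between OMe and OMOM) | [Li+].[O-]C(N1CCN(C)CC1)c1c(OC)c(Br)c(OCOC)cc1OC(C)(C)C=C | intermediate (not isolated)
9 | 3-bromo-2-methoxy-4-(methoxymethoxy)-6-[(2-methylbut-3-en-2-yl)oxy]benzaldehyde | COCOc1cc(OC(C)(C)C=C)c(C=O)c(OC)c1Br | intermediate
10 | methyltriphenylphosphonium bromide | C[P+](c1ccccc1)(c1ccccc1)c1ccccc1.[Br-] | starting material
11 | methylidenetriphenylphosphorane | C=P(c1ccccc1)(c1ccccc1)c1ccccc1 | intermediate (not isolated)
12 | 2-bromo-4-ethenyl-3-methoxy-1-(methoxymethoxy)-5-[(2-methylbut-3-en-2-yl)oxy]benzene | COCOc1cc(OC(C)(C)C=C)c(C=C)c(OC)c1Br | intermediate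
13 | 6-bromo-5-methoxy-7-(methoxymethoxy)-2,2-dimethyl-2H-chromene | COCOc1cc2OC(C)(C)C=Cc2c(OC)c1Br | intermediate
14 | methyl 2-(4-methoxyphenyl)-2-oxoacetate | COC(=O)C(=O)c1ccc(OC)cc1 | starting material
15 | methyl 2,2-dimethoxy-2-(4-methoxyphenyl)acetate | COC(=O)C(OC)(OC)c1ccc(OC)cc1 | intermediate
16 | N,2,2-trimethoxy-2-(4-methoxyphenyl)-N-methylacetamide | CON(C)C(=O)C(OC)(OC)c1ccc(OC)cc1 | intermediate
17 | [5-methoxy-7-(methoxymethoxy)-2,2-dimethyl-2H-chromen-6-yl]lithium | COCOc1cc2OC(C)(C)C=Cc2c(OC)c1[Li] | intermediate (not isolated)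
18 | lithium 1-[5-methoxy-7-(methoxymethoxy)-2,2-dimethyl-2H-chromen-6-yl]-1-[methoxy(methyl)amino]-2,2-dimethoxy-2-(4-methoxyphenyl)ethan-1-olate | [Li+].[O-]C(N(C)OC)(c1c(OC)c2C=CC(C)(C)Oc2cc1OCOC)C(OC)(OC)c1ccc(OC)cc1 | intermediate (not isolated)
19 | 1-[5-methoxy-7-(methoxymethoxy)-2,2-dimethyl-2H-chromen-6-yl]-2,2-dimethoxy-2-(4-methoxyphenyl)ethan-1-one | COCOc1cc2OC(C)(C)C=Cc2c(OC)c1C(=O)C(OC)(OC)c1ccc(OC)cc1 | intermediate
20 | 1-(7-hydroxy-5-methoxy-2,2-dimethyl-2H-chromen-6-yl)-2-(4-methoxyphenyl)ethane-1,2-dione | COc1ccc(C(=O)C(=O)c2c(O)cc3c(c2OC)C=CC(C)(C)O3)cc1 | target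

**Step count**

Total steps: 10. Longest linear sequence: 8 (steps 1 to 6, then 9 and 10); steps 7 and 8 make the side-chain amide.

**Steps most likely to fail**

Step 6. Initiation and turnover may be slow at the twisted, doubly ortho-flanked, electron-rich styrene and at the vinyl group beside the quaternary carbon. Catalyst decay, intermolecular metathesis of the styrene or the [3,3] shift of the allyl aryl ether could then overtake ring closure. The fallback sets out from aldehyde 9, closes the pyran by forming the O1–C2 bond instead, and returns at 13. The tertiary allyl group of 9 is removed with Pd(PPh3)4 and morpholine, which should give 3-bromo-6-hydroxy-2-methoxy-4-(methoxymethoxy)benzaldehyde F4. Excess 2-methylprop-1-enylmagnesium bromide in THF at 0 °C should add to the formyl group to give 1-[3-bromo-6-hydroxy-2-methoxy-4-(methoxymethoxy)phenyl]-3-methylbut-2-en-1-ol F5. Warming this very electron-rich benzylic alcohol in toluene should dehydrate it to the ortho-quinone methide 4-bromo-5-methoxy-3-(methoxymethoxy)-6-(3-methylbut-2-en-1-ylidene)cyclohexa-2,4-dien-1-one F6, whose oxa-6π electrocyclisation should give 13.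

Step 4. Masking of the hindered formyl group may be incomplete, so that the alkyllithium adds to the carbonyl, or SN2′ attack on the allyl aryl ether may compete with ring metalation. The fallback sets out from 5, replaces the in situ mask by a reduction and oxidation pair, and returns at 9. NaBH4 in MeOH should reduce 5 to {2-methoxy-4-(methoxymethoxy)-6-[(2-methylbut-3-en-2-yl)oxy]phenyl}methanol F1. Two equivalents of s-BuLi with TMEDA at −78 °C should deprotonate the hydroxyl and lithiate the ring between OMe and OMOM to give the dilithio derivative of F1, F2. Trapping with BrCl2C–CCl2Br should give {3-bromo-2-methoxy-4-(methoxymethoxy)-6-[(2-methylbut-3-en-2-yl)oxy]phenyl}methanol F3, and MnO2 in CH2Cl2 should oxidise the benzylic alcohol to 9.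

Step 9. The hindered, strongly basic aryllithium may remove a proton from the N-methoxy group of the amide (with loss of formaldehyde), or fail to add to a carbonyl flanked by the quaternary ketal carbon. The fallback sets out from 13 and 15, uses an aldehyde electrophile followed by oxidation, and returns at 19. i-Bu2AlH at −78 °C should reduce ester 15 to 2,2-dimethoxy-2-(4-methoxyphenyl)acetaldehyde F7. Aryllithium 17, made from 13 as in step 9, should add to this less hindered carbonyl to give 1-[5-methoxy-7-(methoxymethoxy)-2,2-dimethyl-2H-chromen-6-yl]-2,2-dimethoxy-2-(4-methoxyphenyl)ethan-1-ol F8. Dess–Martin periodinane in CH2Cl2 should oxidise the alcohol to 19.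

Further compounds
F1 | step 4 | {2-methoxy-4-(methoxymethoxy)-6-[(2-methylbut-3-en-2-yl)oxy]phenyl}methanol | COCOc1cc(OC)c(CO)c(OC(C)(C)C=C)c1
F2 | step 4 | dilithio derivative of F1 (lithium alkoxide, ring lithium between OMe and OMOM) | [Li+].[O-]Cc1c(OC)c([Li])c(OCOC)cc1OC(C)(C)C=C
F3 | step 4 | {3-bromo-2-methoxy-4-(methoxymethoxy)-6-[(2-methylbut-3-en-2-yl)oxy]phenyl}methanol | COCOc1cc(OC(C)(C)C=C)c(CO)c(OC)c1Br
F4 | step 6 | 3-bromo-6-hydroxy-2-methoxy-4-(methoxymethoxy)benzaldehyde | COCOc1cc(O)c(C=O)c(OC)c1Br
F5 | step 6 | 1-[3-bromo-6-hydroxy-2-methoxy-4-(methoxymethoxy)phenyl]-3-methylbut-2-en-1-ol | COCOc1cc(O)c(C(O)C=C(C)C)c(OC)c1Br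
F6 | step 6 | 4-bromo-5-methoxy-3-(methoxymethoxy)-6-(3-methylbut-2-en-1-ylidene)cyclohexa-2,4-dien-1-one | O=C1C=C(OCOC)C(Br)=C(OC)C1=CC=C(C)C
F7 | step 9 | 2,2-dimethoxy-2-(4-methoxyphenyl)acetaldehyde | COC(OC)(C=O)c1ccc(OC)cc1
F8 | step 9 | 1-[5-methoxy-7-(methoxymethoxy)-2,2-dimethyl-2H-chromen-6-yl]-2,2-dimethoxy-2-(4-methoxyphenyl)ethan-1-ol | COCOc1cc2OC(C)(C)C=Cc2c(OC)c1C(O)C(OC)(OC)c1ccc(OC)cc1
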